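The runs stem from a simulated flask for an exercise.

The ratio r of target to starting material says which of the two leads, and I took the even split, r = 1, as the zero of my scale. Saturday's run, Friday's run, larch and maple each carry 0.113 M of coupling partner, so I compared them through one apparent first-order constant k′ for the step to target. This was a crude device: the coupling partner is not in large excess, with 0.113 M against 0.19 M of starting material in Friday's run, so the true rate per unit of starting material falls as the coupling partner is consumed. With k′ held constant and all reacted starting material read as target, r = exp(k′t) − 1, and target equals starting material at τ = ln 2/k′.

| setting | Saturday's | Friday's | larch | maple |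
|---|---|---|---|---|
| starting material | 0.12 M | 0.19 M | 0.087 M | 0.087 M |
| coupling partner | 0.113 M | 0.113 M | 0.113 M | 0.113 M |
| temperature | 55 °C | 74 °C | 70 °C | 78 °C |
| remark | run made earlier | run made earlier |  |  |
| time |  |  | 2.0 h | 2.0 h |

Saturday's run (percent of the starting material charged)

| time / h | starting material / % | side product / % | target / % |
|---|---|---|---|
| 0.250 | 94 | 1 | 2 |
| 0.667 | 92 | 2 | 3 |
| 1.33 | 84 | 2 | 13 |
| 3.00 | 69 | 7 | 23 |

Friday's run (percent of the starting material charged)

| time / min | starting material / % | side product / % | target / % |
|---|---|---|---|
| 8.00 | 92 | 3 | 8 |
| 20.0 | 83 | 3 | 15 |
| 40.0 | 70 | 6 | 22 |
| 90.0 | 62 | 7 | 33 |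

(readings scatter by 1.5 percentage points)

- reactions considered so far: starting material + 2 coupling partner -> side product; starting material + coupling partner <-> target

* which of these there is most of at the end, counted by the starting material in it, larch (starting material / target / side product)
* which of these there is most of at the end, counted by the starting material in it, maple (starting material / target / side product)
* how much there is at the end of the one of these that leads, in percent of the starting material charged: larch
* how much there is at the end of the one of these that leads, in percent of the starting material charged: maple

Which reading had to be good? I interpolated ln τ linearly in temperature, so for larch Saturday's τ weighs 0.211, less than Friday's 0.789. Friday's reading therefore mattered more. I took it at 40.0 min, with 57.2 % of the coupling partner spent, and not at 90.0 min, with 79.0 % spent.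

Friday's run gave τ = 1.69 h, and Saturday's last reading gave 7.23 h. For maple, the even-split time came to 1.25 h, and for larch to 2.30 h.

| Flask | τ | Time | r expected |
|---|---|---|---|
| larch | 2.30 h | 2.0 h | 0.829 |
| maple | 1.25 h | 2.0 h | 2.04 |

So I expected starting material to lead in larch, narrowly, and target in maple. I stopped at leaders and ratios.

The forecast named the same leaders: starting material at 47 % for larch, “This is close, but starting material leads”, and target at 55 % for maple.

    starting material + 2 coupling partner → side product (k = 0.00330 /M²/s, Ea = 74.0 kJ/mol)
    starting material + coupling partner ⇌ target (K = 200 /M, k = 0.00110 /M/s, Ea = 85.0 kJ/mol, ΔH = −47.0 kJ/mol)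
    (constants at 70 °C)

Larch ended with starting material at 47.3 % against target at 41.8 %, r = 0.884. Maple ended with target at 54.6 % against starting material at 33.1 %, r = 1.65, below my 2.04. A reading of maple at 80 min, just past its τ of 1.25 h, showed target at 47.3 % and starting material at 41.6 %. In maple at 0.476 h, the half-life of starting material by the forward step to target, 1.2 h, was shorter than its half-life toward side product. That second half-life was 5.5 h.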